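**Retrosynthetic overview**

1. Feature: in coumarin unit B the axis carbon C8' lies between two oxygen-bearing carbons, C7' (OH) and C8a' (lactone O1'). The benzene ring of B is therefore a 2-aryl resorcinol, the pattern a vinylketene/ynol ether benzannulation gives when the aryl group (C6 of coumarin A) sits on the alkyne.
2. Late disconnections: O-dealkylation at C7' and C7''; lactone C (C3''=C4'' and O1''–C2'') by Perkin–Oglialoro condensation of an O7–CH2CO2H arm with 2-hydroxy-4-methoxybenzaldehyde; lactone B (C4'–C4a') by gold-catalysed hydroarylation of the O8a' propiolate.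
3. Key disconnection: benzene ring of B (C8'–C8a', C6'–C7', C4a'–C8a') from cyclobutenone and a 6-(ethoxyethynyl)coumarin; the axis C6–C8' is made beforehand as an unhindered sp–sp2 bond by Sonogashira coupling.
4. Ring A from 2,4-dihydroxybenzaldehyde by C5 iodination, Wittig lactonization and O7 alkylation with tert-butyl bromoacetate.
5. Order of ring formation: lactone A, benzene B, lactone B, lactone C.

Key step: step 7

Remarks on the chemistry: unprimed locants refer to coumarin A, primed to coumarin B, double-primed to coumarin C. O7 carries a CH2CO2tBu arm through the key step in place of a simple protecting group; this arm later becomes C2''/C3'' of ring C. The C6–C8' axis has only small ortho substituents and is assumed to rotate freely, so no axial configuration is set; the target has no stereocenter.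

**Route**

Step 1
Reactants: 1 2,4-dihydroxybenzaldehyde
Product: 2 2,4-dihydroxy-5-iodobenzaldehyde
Conditions: ICl, AcOH, rt
Reagents that add atoms: iodine monochloride, ClI
Why: Electrophilic aromatic iodination should go mainly to C5 (para to the 2-OH, ortho to the 4-OH), which is less hindered than C3 between the two hydroxyls; the minor 3-iodo isomer is removed by crystallization.

Step 2
Reactants: 2 2,4-dihydroxy-5-iodobenzaldehyde; 3 ethyl (triphenylphosphoranylidene)acetate
Product: 6 7-hydroxy-6-iodocoumarin, via E-cinnamate 4 (not isolated), via Z-cinnamate 5 (not isolated)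
Conditions: PhNEt2, reflux (ca. 215 °C)
Reagents that add atoms: none
Why: Wittig olefination with the stabilized ylide gives mainly the E-cinnamate 4, which at this temperature equilibrates with the Z-isomer 5, and 5 is drained by lactonization of the 2-OH onto the ester with loss of ethanol (Wittig coumarin synthesis).

Step 3
Reactants: 6 7-hydroxy-6-iodocoumarin; 7 tert-butyl bromoacetate
Product: 8 tert-butyl 2-[(6-iodo-2-oxo-2H-chromen-7-yl)oxy]acetate
Conditions: K2CO3, DMF, rt
Reagents that add atoms: none
Why: Williamson etherification of the only phenol with a reactive α-bromo ester under anhydrous carbonate conditions, which leave the lactone closed.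

Step 4
Reactants: 8 tert-butyl 2-[(6-iodo-2-oxo-2H-chromen-7-yl)oxy]acetate; 9 ethoxyacetylene
Product: 10 tert-butyl 2-{[6-(ethoxyethynyl)-2-oxo-2H-chromen-7-yl]oxy}acetate
Conditions: Pd(PPh3)4 (5 mol %), CuI (10 mol %), Et3N, THF, rt; chromatography on Et3N-deactivated silica
Reagents that add atoms: none
Why: Sonogashira coupling (oxidative addition of the aryl iodide to zerovalent palladium, transmetalation from the copper acetylide, reductive elimination) at room temperature and under basic conditions, which the acid-sensitive ynol ether should tolerate.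

Step 5
Reactants: 11 3-oxocyclobutanecarboxylic acid
Product: 12 3-bromocyclobutanone
Conditions: HgO, Br2, CH2Cl2, reflux
Reagents that add atoms: bromine, BrBr
Why: Cristol–Firth variant of the Hunsdiecker bromodecarboxylation, in which the acyl hypobromite loses CO2 by a radical chain and the cyclobutyl radical picks up bromine.

Step 6
Reactants: 12 3-bromocyclobutanone
Product: 13 cyclobut-2-en-1-one
Conditions: n-Bu3N, neat, rt, reduced pressure, product collected in a −78 °C trap and kept cold as a toluene solution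
Reagents that add atoms: none
Why: E1cB dehydrobromination of the β-bromo ketone by the non-nucleophilic, non-volatile amine, with the volatile enone removed from the base as it forms.

Step 7
Reactants: 10 tert-butyl 2-{[6-(ethoxyethynyl)-2-oxo-2H-chromen-7-yl]oxy}acetate; 13 cyclobut-2-en-1-one
Product: 18 tert-butyl 2-{[6-(2-ethoxy-6-hydroxyphenyl)-2-oxo-2H-chromen-7-yl]oxy}acetate, via vinylketene 14 (not isolated), via 4-vinylcyclobutenone 15 (not isolated), via dienylketene 16 (not isolated), via cyclohexadienone 17 (not isolated)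
Conditions: 13 (2 equiv, added slowly as a toluene solution), toluene, 80 °C, argon
Reagents that add atoms: none
Why: Danheiser benzannulation, a known thermal cascade of cyclobutenones with alkoxyalkynes: at 80 °C cyclobutenone 13 opens by four-electron electrocyclic cleavage to vinylketene 14, which is captured by the ynol ether 10 in a regioselective (2+2) cycloaddition to give the 4-vinylcyclobutenone 15. Reversible four-electron opening of 15 gives dienylketene 16, whose ketene carbon closes onto the vinyl terminus by six-electron electrocyclization to the cyclohexa-2,4-dienone 17, and tautomerization to the phenol makes the sequence irreversible and completes the benzene ring of unit B (bonds C8'–C8a', C6'–C7' and C4a'–C8a'). The one selectivity needed is the orientation of the ketene–alkyne addition: the ethoxy group makes the aryl-bearing alkyne carbon (future C8') the nucleophilic terminus, so it bonds to the electrophilic ketene carbonyl carbon (future C8a') and the coumarinyl group ends up between OH and OEt. No stereocenter reaches the product, since the one in 15 is destroyed on ring opening. The temperature is held at 80 °C, below the onset of retro-ene loss of ethylene from the ethyl ynol ether, and cyclobutenone is added slowly so that vinylketene meets the alkyne and not itself or the product phenol.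

Step 8
Reactants: 18 tert-butyl 2-{[6-(2-ethoxy-6-hydroxyphenyl)-2-oxo-2H-chromen-7-yl]oxy}acetate; 19 propiolic acid
Product: 20 2-[7-(2-tert-butoxy-2-oxoethoxy)-2-oxo-2H-chromen-6-yl]-3-ethoxyphenyl prop-2-ynoate
Conditions: DCC, DMAP (cat.), CH2Cl2, 0 °C
Reagents that add atoms: none
Why: Steglich esterification of the only free hydroxyl (O8a'), run cold to suppress conjugate addition to the propiolate.

Step 9
Reactants: 20 2-[7-(2-tert-butoxy-2-oxoethoxy)-2-oxo-2H-chromen-6-yl]-3-ethoxyphenyl prop-2-ynoate
Product: 21 tert-butyl 2-{[6-(7-ethoxy-2-oxo-2H-chromen-8-yl)-2-oxo-2H-chromen-7-yl]oxy}acetate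
Conditions: Ph3PAuCl (5 mol %), AgSbF6 (5 mol %), CH2Cl2, rt
Reagents that add atoms: none
Why: Intramolecular hydroarylation of an aryl propiolate by cationic monovalent gold (π-activation, 6-endo-dig Friedel–Crafts attack, protodeauration) at C4a', the only free position ortho to the ester oxygen and para to the ethoxy group, so lactone B can close in one sense only.

Step 10
Reactants: 21 tert-butyl 2-{[6-(7-ethoxy-2-oxo-2H-chromen-8-yl)-2-oxo-2H-chromen-7-yl]oxy}acetate
Product: 22 2-{[6-(7-ethoxy-2-oxo-2H-chromen-8-yl)-2-oxo-2H-chromen-7-yl]oxy}acetic acid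
Conditions: TFA, CH2Cl2, rt
Reagents that add atoms: none
Why: Acidolysis of the tert-butyl ester by loss of the tert-butyl cation as isobutene, under conditions to which lactones and the aryl ethyl ether are inert.

Step 11
Reactants: 22 2-{[6-(7-ethoxy-2-oxo-2H-chromen-8-yl)-2-oxo-2H-chromen-7-yl]oxy}acetic acid; 23 2-hydroxy-4-methoxybenzaldehyde
Product: 26 7-ethoxy-8-{7-[(7-methoxy-2-oxo-2H-chromen-3-yl)oxy]-2-oxo-2H-chromen-6-yl}-2H-chromen-2-one, via mixed anhydride 24 (not isolated), via aryl ester 25 (not isolated)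
Conditions: Ac2O, Et3N, 120 °C
Reagents that add atoms: none
Why: Perkin–Oglialoro coumarin synthesis, the classical route from aryloxyacetic acids and salicylaldehydes to 3-aryloxycoumarins: the mixed anhydride 24 acylates the phenol of 23, and the activated OCH2 of ester 25 undergoes intramolecular aldol condensation with the ortho aldehyde to form C3''=C4''.

Step 12
Reactants: 26 7-ethoxy-8-{7-[(7-methoxy-2-oxo-2H-chromen-3-yl)oxy]-2-oxo-2H-chromen-6-yl}-2H-chromen-2-one
Product: 27 7-hydroxy-8-{7-[(7-hydroxy-2-oxo-2H-chromen-3-yl)oxy]-2-oxo-2H-chromen-6-yl}-2H-chromen-2-one (target, CNP0215289.0)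
Conditions: BBr3 (8 equiv), CH2Cl2, −78 °C to rt; then H2O
Reagents that add atoms: none
Why: BBr3 dealkylation of aryl alkyl ethers (O-coordination, then bromide attack at the sp3 carbon) should remove the ethyl and methyl groups, while the C7–O–C3'' diaryl-type ether has no sp3 carbon to attack and coumarin lactones re-form on aqueous work-up.

**Compound list**

1 | 2,4-dihydroxybenzaldehyde | O=Cc1ccc(O)cc1O | starting material
2 | 2,4-dihydroxy-5-iodobenzaldehyde | O=Cc1cc(I)c(O)cc1O | intermediate
3 | ethyl (triphenylphosphoranylidene)acetate | CCOC(=O)C=P(c1ccccc1)(c1ccccc1)c1ccccc1 | starting material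
4 | ethyl (E)-3-(2,4-dihydroxy-5-iodophenyl)prop-2-enoate | CCOC(=O)/C=C/c1cc(I)c(O)cc1O | intermediate
5 | ethyl (Z)-3-(2,4-dihydroxy-5-iodophenyl)prop-2-enoate | CCOC(=O)/C=C\c1cc(I)c(O)cc1O | intermediate
6 | 7-hydroxy-6-iodocoumarin | O=c1ccc2cc(I)c(O)cc2o1 | intermediate
7 | tert-butyl bromoacetate | CC(C)(C)OC(=O)CBr | starting material
8 | tert-butyl 2-[(6-iodo-2-oxo-2H-chromen-7-yl)oxy]acetate | O=c1ccc2cc(I)c(OCC(=O)OC(C)(C)C)cc2o1 | intermediate
9 | ethoxyacetylene | C#COCC | starting material
10 | tert-butyl 2-{[6-(ethoxyethynyl)-2-oxo-2H-chromen-7-yl]oxy}acetate | O=c1ccc2cc(C#COCC)c(OCC(=O)OC(C)(C)C)cc2o1 | intermediate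
11 | 3-oxocyclobutanecarboxylic acid | O=C1CC(C1)C(O)=O | starting material
12 | 3-bromocyclobutanone | O=C1CC(Br)C1 | intermediate
13 | cyclobut-2-en-1-one | O=C1C=CC1 | intermediate
14 | vinylketene (buta-1,3-dien-1-one) | C=CC=C=O | intermediate
15 | tert-butyl 2-{[6-(2-ethoxy-3-ethenyl-4-oxocyclobut-1-en-1-yl)-2-oxo-2H-chromen-7-yl]oxy}acetate (racemic) | O=c1ccc2cc(C3=C(OCC)C(C=C)C3=O)c(OCC(=O)OC(C)(C)C)cc2o1 | intermediate
16 | tert-butyl 2-{[6-((3E)-3-ethoxy-1-oxohexa-1,3,5-trien-2-yl)-2-oxo-2H-chromen-7-yl]oxy}acetate (ketene carbon and vinyl group cis) | O=C=C(c1cc2ccc(=O)oc2cc1OCC(=O)OC(C)(C)C)/C(OCC)=C\C=C | intermediate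
17 | tert-butyl 2-{[6-(2-ethoxy-6-oxocyclohexa-1,3-dien-1-yl)-2-oxo-2H-chromen-7-yl]oxy}acetate | O=C1CC=CC(OCC)=C1c1cc2ccc(=O)oc2cc1OCC(=O)OC(C)(C)C | intermediate
18 | tert-butyl 2-{[6-(2-ethoxy-6-hydroxyphenyl)-2-oxo-2H-chromen-7-yl]oxy}acetate | O=c1ccc2cc(-c3c(O)cccc3OCC)c(OCC(=O)OC(C)(C)C)cc2o1 | intermediate
19 | propiolic acid | C#CC(O)=O | starting material
20 | 2-[7-(2-tert-butoxy-2-oxoethoxy)-2-oxo-2H-chromen-6-yl]-3-ethoxyphenyl prop-2-ynoate | O=c1ccc2cc(-c3c(OC(=O)C#C)cccc3OCC)c(OCC(=O)OC(C)(C)C)cc2o1 | intermediate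
21 | tert-butyl 2-{[6-(7-ethoxy-2-oxo-2H-chromen-8-yl)-2-oxo-2H-chromen-7-yl]oxy}acetate | O=c1ccc2cc(-c3c(OCC)ccc4ccc(=O)oc34)c(OCC(=O)OC(C)(C)C)cc2o1 | intermediate
22 | 2-{[6-(7-ethoxy-2-oxo-2H-chromen-8-yl)-2-oxo-2H-chromen-7-yl]oxy}acetic acid | O=c1ccc2cc(-c3c(OCC)ccc4ccc(=O)oc34)c(OCC(=O)O)cc2o1 | intermediate
23 | 2-hydroxy-4-methoxybenzaldehyde | COc1ccc(C=O)c(O)c1 | starting material
24 | acetic 2-{[6-(7-ethoxy-2-oxo-2H-chromen-8-yl)-2-oxo-2H-chromen-7-yl]oxy}acetic anhydride | O=c1ccc2cc(-c3c(OCC)ccc4ccc(=O)oc34)c(OCC(=O)OC(C)=O)cc2o1 | intermediate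
25 | 2-formyl-5-methoxyphenyl 2-{[6-(7-ethoxy-2-oxo-2H-chromen-8-yl)-2-oxo-2H-chromen-7-yl]oxy}acetate | O=c1ccc2cc(-c3c(OCC)ccc4ccc(=O)oc34)c(OCC(=O)Oc3cc(OC)ccc3C=O)cc2o1 | intermediate
26 | 7-ethoxy-8-{7-[(7-methoxy-2-oxo-2H-chromen-3-yl)oxy]-2-oxo-2H-chromen-6-yl}-2H-chromen-2-one | O=c1ccc2cc(-c3c(OCC)ccc4ccc(=O)oc34)c(Oc3cc4ccc(OC)cc4oc3=O)cc2o1 | intermediate
27 | 7-hydroxy-8-{7-[(7-hydroxy-2-oxo-2H-chromen-3-yl)oxy]-2-oxo-2H-chromen-6-yl}-2H-chromen-2-one | O=c1ccc2cc(-c3c(O)ccc4ccc(=O)oc34)c(Oc3cc4ccc(O)cc4oc3=O)cc2o1 | target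

**Step count**

Total steps: 12. Longest linear sequence: 10 steps (steps 1–4 and 7–12 from compound 1); steps 5 and 6 form the two-step side branch to cyclobutenone.

**Steps most likely to fail and fallbacks**

1. Step 7 (key step). Cyclobutenone and vinylketene may oligomerize faster than the hindered aryl ynol ether captures the ketene. The ynol ether may lose ethylene by a retro-ene reaction on prolonged heating. The product phenol may be O-acylated by vinylketene. Fallback, from iodide 8 and returning at 18: Miyaura borylation of 8 (bis(pinacolato)diboron, PdCl2(dppf), KOAc, dioxane, 80 °C) should give tert-butyl 2-{[2-oxo-6-(4,4,5,5-tetramethyl-1,3,2-dioxaborolan-2-yl)-2H-chromen-7-yl]oxy}acetate F1. In parallel, commercial 2-bromoresorcinol is mono-O-ethylated (EtI, 1 equiv, K2CO3, acetone) to 2-bromo-3-ethoxyphenol F2, separated from diether and diol. Suzuki–Miyaura coupling of F1 with F2 (Pd(OAc)2, SPhos, K3PO4, toluene/H2O, 90 °C) should then give the tri-ortho-substituted biaryl 18, with the benzene ring of B bought rather than built.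

2. Step 4. The ynol ether may hydrate to the arylacetate on work-up or chromatography. Ethoxyacetylene may dimerize oxidatively under copper, or add the amine. Fallback, from 8 and returning at 10: Stille coupling of 8 with commercial tributyl(ethoxyethynyl)stannane (Pd(PPh3)4, toluene, 70 °C), which needs neither copper, amine nor free ethoxyacetylene, should give 10 directly; this fallback makes no new compound (F0).

3. Step 12. Cleavage of the hindered C7' ethyl ether may be slow, and long exposure of the sparingly soluble trilactone to excess BBr3 may erode the C7–O–C3'' linkage. Fallback, from 21 and returning at 27: BBr3 (CH2Cl2, −78 °C to rt) is applied to the simpler, more soluble bicoumarin 21, where it should cleave the ethyl ether and the tert-butyl ester together to give 2-{[6-(7-hydroxy-2-oxo-2H-chromen-8-yl)-2-oxo-2H-chromen-7-yl]oxy}acetic acid F3. Perkin–Oglialoro condensation of F3 with 2,4-dihydroxybenzaldehyde 1 (Ac2O, Et3N, 120 °C) acetylates both phenols in the flask and should give 2-oxo-3-{[6-(7-acetoxy-2-oxo-2H-chromen-8-yl)-2-oxo-2H-chromen-7-yl]oxy}-2H-chromen-7-yl acetate F4. Acid methanolysis of the two aryl acetates (HCl, MeOH, 50 °C) then gives 27 under conditions that leave the lactones closed.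

**Further compounds**

F1 | step 7 | tert-butyl 2-{[2-oxo-6-(4,4,5,5-tetramethyl-1,3,2-dioxaborolan-2-yl)-2H-chromen-7-yl]oxy}acetate | O=c1ccc2cc(B3OC(C)(C)C(C)(C)O3)c(OCC(=O)OC(C)(C)C)cc2o1
F2 | step 7 | 2-bromo-3-ethoxyphenol | CCOc1cccc(O)c1Br
F0 | step 4 | none | none
F3 | step 12 | 2-{[6-(7-hydroxy-2-oxo-2H-chromen-8-yl)-2-oxo-2H-chromen-7-yl]oxy}acetic acid | O=c1ccc2cc(-c3c(O)ccc4ccc(=O)oc34)c(OCC(=O)O)cc2o1
F4 | step 12 | 2-oxo-3-{[6-(7-acetoxy-2-oxo-2H-chromen-8-yl)-2-oxo-2H-chromen-7-yl]oxy}-2H-chromen-7-yl acetate | O=c1ccc2cc(-c3c(OC(C)=O)ccc4ccc(=O)oc34)c(Oc3cc4ccc(OC(C)=O)cc4oc3=O)cc2o1
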